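**Retrosynthetic overview**

1. The route rests on the β-hydroxy ester chain O–C(=O)–CH2–CH(OH)–CH3 on the C1 oxygen of the central benzene ring (C1 (S)-3-hydroxybutanoyloxy, C2 OH, C3 4-hydroxyphenyl, C4 3-phenylpropanoyloxy, C5 OH, C6 4-hydroxyphenyl). Retrosynthetically this chain is a phenol O–H, one CO and (S)-propylene oxide.
2. Key disconnection: the C(=O)–O(C1) and CH2–C(=O) bonds are cut together to phenol 8, CO 10 and epoxide 9 (cobalt-catalysed carbonylative epoxide opening). The carbinol centre is bought with the epoxide.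
3. Phenol 8 comes from the centrosymmetric hydroquinone 6 by mono-acylation with 3-phenylpropanoyl chloride, and 6 from terphenylquinone 5 by dithionite reduction.
4. The two aryl bonds at C3 and C6 are made by a double Suzuki–Miyaura coupling on 2,5-bis(benzyloxy)-3,6-dibromoquinone 3, which is made from bromanil and benzyl alkoxide.
5. No ring is formed at any stage: the central ring comes from bromanil and the outer rings from the boronic acid. The four benzyl ethers are removed last by neutral hydrogenolysis.

Key step: step 5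

Remark on the chemistry: the central ring keeps the numbering C1–C6 given above throughout. Hydroquinone 6 has an inversion centre, so its two free hydroxyls are equivalent and mono-acylation raises no regiochemical question.

**Step 1**
Reactants: 1 bromanil (2,3,5,6-tetrabromo-1,4-benzoquinone); 2 benzyl alcohol
Product: 3 2,5-bis(benzyloxy)-3,6-dibromo-1,4-benzoquinone
Conditions: 2 (2.1 equiv), NaH (2.1 equiv), THF, 0 °C; then 1, THF, −40 to 0 °C
Reagents that add atoms: benzyl alcohol (compound 2), OCc1ccccc1
Why: Twofold addition–elimination of an alkoxide on a tetrahaloquinone, in which the first benzyloxy group deactivates, as a vinylogous ester, the carbonyl it is conjugated with and so steers the second alkoxide to C5, as in the standard preparation of 2,5-dibromo-3,6-dimethoxybenzoquinone from bromanil and methoxide.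

**Step 2**
Reactants: 3 2,5-bis(benzyloxy)-3,6-dibromo-1,4-benzoquinone; 4 4-(benzyloxy)phenylboronic acid (2.4 equiv)
Product: 5 2,5-bis(benzyloxy)-3,6-bis[4-(benzyloxy)phenyl]-1,4-benzoquinone
Conditions: Pd(PPh3)4 (5 mol%), K2CO3, 1,4-dioxane/H2O (10:1), 80 °C
Reagents that add atoms: 4-(benzyloxy)phenylboronic acid (compound 4), OB(O)c1ccc(OCc2ccccc2)cc1
Why: Double Suzuki–Miyaura coupling at the two enone-activated vinylic C–Br bonds of a 2,5-dialkoxy-3,6-dibromoquinone, the established entry to 2,5-diaryl-3,6-dialkoxyquinones of the terphenylquinone family.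

**Step 3**
Reactants: 5 2,5-bis(benzyloxy)-3,6-bis[4-(benzyloxy)phenyl]-1,4-benzoquinone
Product: 6 2,5-bis(benzyloxy)-3,6-bis[4-(benzyloxy)phenyl]benzene-1,4-diol
Conditions: Na2S2O4 (excess), THF/H2O, rt, argon; crude diol carried on at once
Reagents that add atoms: none
Why: Dithionite reduction of a quinone to its hydroquinone, which leaves benzyl ethers and biaryl bonds untouched.

**Step 4**
Reactants: 6 2,5-bis(benzyloxy)-3,6-bis[4-(benzyloxy)phenyl]benzene-1,4-diol; 7 3-phenylpropanoyl chloride (0.95 equiv)
Product: 8 2,5-bis(benzyloxy)-3,6-bis[4-(benzyloxy)phenyl]-4-hydroxyphenyl 3-phenylpropanoate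
Conditions: 7 (slow addition), pyridine (3 equiv), DMAP (5 mol%), CH2Cl2, −20 to 0 °C, argon
Reagents that add atoms: 3-phenylpropanoyl chloride (compound 7), O=C(Cl)CCc1ccccc1
Why: Acylation of a phenol by an acid chloride under nucleophilic catalysis, in which either of the two equivalent hydroxyls gives 8, the slight deficit of 7 at low temperature should limit diester formation, and unreacted 6 and diester are separable and recyclable.

**Step 5**
Reactants: 8 2,5-bis(benzyloxy)-3,6-bis[4-(benzyloxy)phenyl]-4-hydroxyphenyl 3-phenylpropanoate; 9 (S)-propylene oxide [(S)-2-methyloxirane] (1.5 equiv, added in portions); 10 carbon monoxide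
Product: 11 4-(3-phenylpropanoyloxy)-2,5-bis(benzyloxy)-3,6-bis[4-(benzyloxy)phenyl]phenyl (S)-3-hydroxybutanoate
Conditions: Co2(CO)8 (10 mol%), 3-hydroxypyridine (20 mol%), CO (40 bar), THF, 55 °C
Reagents that add atoms: (S)-propylene oxide (compound 9), C[C@H]1CO1; carbon monoxide (compound 10), [C-]#[O+]
Why: Proposed new method: Co2(CO)8 is disproportionated by 3-hydroxypyridine to the anion [Co(CO)4]−, which displaces the epoxide oxygen of 9 by backside attack at the terminal CH2 (the epoxide being activated by hydrogen bonding), CO then inserts into the Co–CH2 bond to give a (S)-3-hydroxybutanoylcobalt tetracarbonyl, and its acyl group is shuttled through an acylpyridinium or 3-pyridyl ester to the phenoxide of 8 with return of HCo(CO)4, so that the CH2–C(=O) and C(=O)–OAr bonds arise in one operation. The closest known reaction is the Co2(CO)8/3-hydroxypyridine-catalysed alkoxycarbonylation of terminal epoxides with simple alcohols to β-hydroxy esters, which runs with retention of the epoxide configuration; a di-ortho-substituted phenol as acyl acceptor is the untested part, made plausible by the ease with which phenoxides are O-acylated by acylpyridinium ions. No ring is closed. No stereocentre is created: the bond between oxygen and the methyl-bearing carbon of 9 stays intact throughout, so the configuration of the epoxide is carried unchanged into the (S)-carbinol. The step needs attack at CH2 only, which the methyl group enforces against the bulky, soft cobaltate, and it needs acyl transfer to the phenol to outrun β-lactone closure, alkyl–oxygen opening of that lactone and acylation of the product carbinol; the protic, Lewis-acid-free medium keeps the β-oxygen as a weakly nucleophilic hydroxyl, the phenol of 8 is the most acidic O–H present and thus the one delivered as its anion by the pyridine base, and the epoxide is fed in portions. The benzyl ethers at C2 and C5 leave no neighbouring hydroxyl to which either acyl group could migrate.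

**Step 6**
Reactants: 11 4-(3-phenylpropanoyloxy)-2,5-bis(benzyloxy)-3,6-bis[4-(benzyloxy)phenyl]phenyl (S)-3-hydroxybutanoate
Product: 12 2,5-dihydroxy-3,6-bis(4-hydroxyphenyl)-4-(3-phenylpropanoyloxy)phenyl (S)-3-hydroxybutanoate (CNP0296884.1)
Conditions: H2 (1 atm), 10% Pd/C, EtOAc, rt
Reagents that add atoms: none
Why: Hydrogenolysis of four aryl benzyl ethers over palladium on carbon in a neutral aprotic solvent, which should leave both aryl esters and the secondary carbinol in place and supplies no base to drive acyl migration onto the freed C2 and C5 hydroxyls.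

**Compound list**

1 | bromanil (2,3,5,6-tetrabromo-1,4-benzoquinone) | O=C1C(Br)=C(Br)C(=O)C(Br)=C1Br | starting material
2 | benzyl alcohol | OCc1ccccc1 | starting material
3 | 2,5-bis(benzyloxy)-3,6-dibromo-1,4-benzoquinone | O=C1C(OCc2ccccc2)=C(Br)C(=O)C(OCc2ccccc2)=C1Br | intermediate
4 | 4-(benzyloxy)phenylboronic acid | OB(O)c1ccc(OCc2ccccc2)cc1 | starting material
5 | 2,5-bis(benzyloxy)-3,6-bis[4-(benzyloxy)phenyl]-1,4-benzoquinone | O=C1C(OCc2ccccc2)=C(c2ccc(OCc3ccccc3)cc2)C(=O)C(OCc2ccccc2)=C1c1ccc(OCc2ccccc2)cc1 | intermediate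
6 | 2,5-bis(benzyloxy)-3,6-bis[4-(benzyloxy)phenyl]benzene-1,4-diol | Oc1c(OCc2ccccc2)c(-c2ccc(OCc3ccccc3)cc2)c(O)c(OCc2ccccc2)c1-c1ccc(OCc2ccccc2)cc1 | intermediate
7 | 3-phenylpropanoyl chloride | O=C(Cl)CCc1ccccc1 | starting material
8 | 2,5-bis(benzyloxy)-3,6-bis[4-(benzyloxy)phenyl]-4-hydroxyphenyl 3-phenylpropanoate | Oc1c(OCc2ccccc2)c(-c2ccc(OCc3ccccc3)cc2)c(OC(=O)CCc2ccccc2)c(OCc2ccccc2)c1-c1ccc(OCc2ccccc2)cc1 | intermediate
9 | (S)-propylene oxide [(S)-2-methyloxirane] | C[C@H]1CO1 | starting material
10 | carbon monoxide | [C-]#[O+] | starting material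
11 | 4-(3-phenylpropanoyloxy)-2,5-bis(benzyloxy)-3,6-bis[4-(benzyloxy)phenyl]phenyl (S)-3-hydroxybutanoate | C[C@H](O)CC(=O)Oc1c(OCc2ccccc2)c(-c2ccc(OCc3ccccc3)cc2)c(OC(=O)CCc2ccccc2)c(OCc2ccccc2)c1-c1ccc(OCc2ccccc2)cc1 | intermediate
12 | 2,5-dihydroxy-3,6-bis(4-hydroxyphenyl)-4-(3-phenylpropanoyloxy)phenyl (S)-3-hydroxybutanoate | C[C@H](O)CC(=O)Oc1c(O)c(-c2ccc(O)cc2)c(OC(=O)CCc2ccccc2)c(O)c1-c1ccc(O)cc1 | target

**Step count**

Total steps: 6. Longest linear sequence: 6 steps (from bromanil 1 to 12).

**Steps most likely to fail**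

Step 5 (proposed new method). Acyl transfer from the β-hydroxyacylcobalt species to the hindered phenoxide may be slower than its closure to β-butyrolactone, than ether formation by alkyl–oxygen opening of that lactone, or than chain growth at the carbinol of the product. Intermolecular scrambling of the existing aryl ester is a further drain. The fallback uses known chemistry, sets out from 8 and rejoins the route at 12. Commercial methyl (S)-3-hydroxybutanoate (C[C@H](O)CC(=O)OC) is O-benzylated with benzyl 2,2,2-trichloroacetimidate and catalytic TfOH in CH2Cl2/cyclohexane to methyl (S)-3-(benzyloxy)butanoate F1. Saponification with LiOH in THF/H2O gives (S)-3-(benzyloxy)butanoic acid F2. Steglich esterification of F2 with phenol 8 (EDC·HCl, DMAP, CH2Cl2, 0 °C to rt) should give 4-(3-phenylpropanoyloxy)-2,5-bis(benzyloxy)-3,6-bis[4-(benzyloxy)phenyl]phenyl (S)-3-(benzyloxy)butanoate F3. Hydrogenolysis (H2, Pd/C, EtOAc) then removes all five benzyl groups and gives 12 directly.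

Step 4. Over-acylation and incomplete conversion may give a statistical mixture, and unreacted diol may re-oxidise in air during separation. The fallback sets out from 6 and returns at 8. Exhaustive acylation with excess 7 (Et3N, DMAP, CH2Cl2) gives 2,5-bis(benzyloxy)-3,6-bis[4-(benzyloxy)phenyl]-1,4-phenylene bis(3-phenylpropanoate) F4, which is stable to air and easily purified. One acyl group is then removed by aminolysis with pyrrolidine (1.0 equiv, THF, 0 °C). The phenoxide set free by the first cleavage is a strong para donor and turns the remaining aryloxy group into a much poorer leaving group, so the second cleavage should lag and 8 should accumulate.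

Step 2. The quinone may be reduced by the palladium/boronic acid system, the benzyl vinylogous esters may hydrolyse in the basic aqueous medium, and the second coupling may stall. The fallback sets out from 3 and returns at 6, bypassing 5. Dithionite reduction of 3 gives 2,5-bis(benzyloxy)-3,6-dibromobenzene-1,4-diol F5. Protection with MOMCl and iPr2NEt in CH2Cl2 gives 1,4-bis(benzyloxy)-2,5-dibromo-3,6-bis(methoxymethoxy)benzene F6. Double Suzuki–Miyaura coupling of this redox-inert aryl dibromide with 4 (Pd(OAc)2, SPhos, K3PO4, toluene/H2O, 100 °C) should give 1,4-bis(benzyloxy)-2,5-bis[4-(benzyloxy)phenyl]-3,6-bis(methoxymethoxy)benzene F7. Cleavage of the two MOM ethers with HCl in MeOH/THF under argon then gives hydroquinone 6.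

**Further compounds**

F1 | step 5 | methyl (S)-3-(benzyloxy)butanoate | C[C@H](OCc1ccccc1)CC(=O)OC
F2 | step 5 | (S)-3-(benzyloxy)butanoic acid | C[C@H](OCc1ccccc1)CC(=O)O
F3 | step 5 | 4-(3-phenylpropanoyloxy)-2,5-bis(benzyloxy)-3,6-bis[4-(benzyloxy)phenyl]phenyl (S)-3-(benzyloxy)butanoate | C[C@H](OCc1ccccc1)CC(=O)Oc1c(OCc2ccccc2)c(-c2ccc(OCc3ccccc3)cc2)c(OC(=O)CCc2ccccc2)c(OCc2ccccc2)c1-c1ccc(OCc2ccccc2)cc1
F4 | step 4 | 2,5-bis(benzyloxy)-3,6-bis[4-(benzyloxy)phenyl]-1,4-phenylene bis(3-phenylpropanoate) | O=C(CCc1ccccc1)Oc1c(OCc2ccccc2)c(-c2ccc(OCc3ccccc3)cc2)c(OC(=O)CCc2ccccc2)c(OCc2ccccc2)c1-c1ccc(OCc2ccccc2)cc1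
F5 | step 2 | 2,5-bis(benzyloxy)-3,6-dibromobenzene-1,4-diol | Oc1c(OCc2ccccc2)c(Br)c(O)c(OCc2ccccc2)c1Br
F6 | step 2 | 1,4-bis(benzyloxy)-2,5-dibromo-3,6-bis(methoxymethoxy)benzene | COCOc1c(OCc2ccccc2)c(Br)c(OCOC)c(OCc2ccccc2)c1Br
F7 | step 2 | 1,4-bis(benzyloxy)-2,5-bis[4-(benzyloxy)phenyl]-3,6-bis(methoxymethoxy)benzene | COCOc1c(OCc2ccccc2)c(-c2ccc(OCc3ccccc3)cc2)c(OCOC)c(OCc2ccccc2)c1-c1ccc(OCc2ccccc2)cc1
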